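The runs come from a simulation for substances that don't exist; scatter was added.

| flask | substrate | coupling partner | catalyst | time |
|---|---|---|---|---|
| cedar | 0.500 M | 0.550 M | 0.0150 M |  |
| oak | 0.300 M | 0.350 M | 0.0150 M |  |
| birch | 0.500 M | 1.10 M | 0.0150 M |  |
| ash | 0.500 M | 0.550 M | 0.0300 M |  |
| elm | 0.500 M | 0.550 M | 0.0690 M | 16 h |

| run | time / h | [substrate] / M |
|---|---|---|
| cedar run | 2.3 | 0.4105 |
| cedar run | 4.6 | 0.3860 |
| cedar run | 6.9 | 0.3736 |
| cedar run | 9.1 | 0.3631 |
| cedar run | 11 | 0.3649 |
| cedar run | 14 | 0.3597 |
| cedar run | 16 | 0.3606 |
| oak run | 2.3 | 0.2544 |
| oak run | 4.6 | 0.2386 |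
| oak run | 6.9 | 0.2333 |
| oak run | 9.1 | 0.2275 |
| oak run | 11 | 0.2242 |
| oak run | 14 | 0.2216 |
| oak run | 16 | 0.2182 |
| birch run | 2.3 | 0.3779 |
| birch run | 4.6 | 0.3516 |
| birch run | 6.9 | 0.3407 |
| birch run | 9.1 | 0.3333 |
| birch run | 11 | 0.3313 |
| birch run | 14 | 0.3269 |
| birch run | 16 | 0.3256 |
| ash run | 2.3 | 0.3425 |
| ash run | 4.6 | 0.3163 |
| ash run | 6.9 | 0.3031 |
| ash run | 9.1 | 0.3000 |
| ash run | 11 | 0.2973 |
| ash run | 14 | 0.2943 |
| ash run | 16 | 0.2936 |

(readings scatter by 0.002 M)

- Overall: substrate + coupling partner -> product, with catalyst as catalyst.
- Constant volume, constant temperature.
- "The second partner" is coupling partner.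
- An order is taken over about fifteen percent of the charge, up and down.

1. the power of [substrate] that the first rate follows, about the charge of the cedar run; measure it at two percent of substrate made into product (one fixed amount of product, the same in the runs compared)
2. the power of [coupling partner] that the first rate follows, about the charge of the cedar run; measure it at two percent of substrate made into product
3. substrate in the elm run at 16 h, as a share of the substrate charged
4. which of these the readings show (the product decays / the second partner is lost by itself / the second partner is lost in pairs)

**One ratio.** Two constants enter where these flasks stop: k for coupling, which acts through the catalyst, and q for the loss of partner. At their last readings oak and cedar stand at nearly the same share of substrate, 72.7% and 72.1%, on similar partner-to-substrate charges r and different absolute charges. A loss in pairs gives this scale-free stop, so take coupling as k·c·S·R and loss as q·R². Their ratio is g·R/S, with g = q/(k·c), a selectivity factor. Counting each stall as zero partner, the end share y obeys y^(1−g) = 1 + (g−1)·r.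

**From above.** Elm holds more catalyst than ash, so I expect it to stop no higher than ash's reading of 58.7%.

**From below.** Ash's partner charge, divided by the substrate turned, leaves 1.66 of partner wasted per substrate turned; cedar's figure is 2.95. Waste times catalyst is smaller in cedar than in ash. Scaling ash's waste inversely with catalyst should therefore understate elm's waste, which puts elm's share at 36.2% or above.

**Tightening.** My own reckoning solves the law for ash, whose catalyst lies closer to elm's than cedar's does. A trial g−1 of 2.50 returns 2.48, so 0.104 M is the tie catalyst, the level where g equals 1. For elm, g is 1.51, and the law gives 41.8%.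

**The forecast.** Working from cedar instead, the forecast says 42.3% for elm, slightly above my figure and inside the bracket, with orders about the cedar charge of 1.17 in substrate and 1.02 in partner. Its choice is that the second partner is lost in pairs: “That points to loss in pairs”.

**The flask.** Elm gives 42.1%; about the cedar charge the orders are 1.2 in substrate and 1.0 in partner, and the readings show that the second partner is lost in pairs.

    catalyst + substrate + coupling partner → product + catalyst (29.81 M⁻² h⁻¹)
    2 coupling partner → lost reagent (1.580 M⁻¹ h⁻¹)

**Why it stops.** Elm's catalyst stays below the tie catalyst, so by this reckoning, at equal concentrations of substrate and partner, the pair step in elm wastes 1.51 of partner for each one coupled. On cedar, a flask not used to obtain it, the tie catalyst gives g of 6.97 and an end share of 71.2%, against the 72.1% read. The reaction of two coupling partner to lost reagent is what holds elm's substrate up: the elm run without that reaction ends at 2.13% instead of 42.1%, a change of 40 percentage points.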